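## The problem

Compound 20 (the target) is pentacyclic: a cyclohexene (ring A), a seven-membered enol lactone (ring B, a 2-benzoxepin-1-one), a benzene ring (ring C), a 1,4-quinone (ring D) and a 1,4-thiazine 1,1-dioxide (ring E). Local numbering used below: C1 is the quaternary carbon (CH3, aryl), C2 the ring A carbon with the exocyclic double bond to C7 (the enol CH bonded to the lactone oxygen), C3 (bearing CH3)=C4 the ring alkene, C5 and C6 the two CH2 groups.

- C1 is the only stereocentre, an all-carbon benzylic quaternary carbon. No second centre can relay to it, so it must be set absolutely by a catalyst or by transfer from a centre that is destroyed afterwards.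
- The dienol ester O–C7=C2–C3=C4 is an acyl donor and a masked β,γ-unsaturated aldehyde. It will not survive amines, hydroxide, strong acid or peracids, so all heteroatom work on rings D and E has to be finished before ring B exists.
- In ring E the nitrogen sits next to the quinone carbonyl that is para-related to the lactone carbonyl on ring C, the sulfur next to the other. Hypotaurine adds to an unsymmetrical naphthoquinone with little preference unless ring C carries a strongly biasing group.
- The feature that makes the key step possible is ring A itself: a cyclohex-2-ene (C3=C4) with an exocyclic C2=C7 double bond at the allylic carbon. That is exactly what a vinylallene leaves behind after a [4+2] cycloaddition with an alkene C1=C6.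
- The oxygen on C7 is acylated by the benzoate whose ortho carbon carries C1. The ester is therefore a ready-made five-atom tether between the allene terminus C7 and an isopropenyl group (C1, C6, CH3) on the arene.
- An allenyl ester O–C7H=C2=C3 is the [3,3] isomer of a tertiary propargylic ester at C3, a centre that is easy to set.

## Retrosynthesis

**20 to 18 (via 19).** Cutting C1–C2 and C5–C6 (retro-[4+2]) opens rings A and B at once and gives the vinylallenyl ester 19. A retro-[3,3] shift then moves the carboxylate from C7 back to C3 and gives the tertiary propargylic ester 18. The neighbouring cuts (C1–aryl, or the lactone C–O) leave a quaternary centre to be made on an existing ring. This cut removes both rings, the quaternary centre and the dienol ester in one isomerisation, and 18 has a single tertiary carbinol stereocentre. The forward reaction must be a suprafacial 1,3-acyloxy shift followed by cycloaddition on the face of the diene that carries the ester oxygen. Because 20 is the product, nothing has to be done in the presence of the dienol lactone.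

**18 to 12 and 16.** The ester C–O bond is cut to give the thiazine-quinone acid 12 and (R)-3-methylpent-1-en-4-yn-3-ol 16. This is the convergent point. The forward reaction is acylation of a tertiary alcohol without ionising it.

**16 to 13 (via 15, 14).** The vinyl group of 16 comes from an epoxide CH2 plus one ylide carbon, the ethynyl group from a CH2OH. Both are present in commercial (S)-2-methylglycidol 13, and the C–O bond of the stereocentre is never broken. The alternative, asymmetric alkynylation of methyl vinyl ketone, would have to tell CH3 from vinyl.

**12 to 8 (via 11, 9).** The aryl–isopropenyl bond is cut (Suzuki–Miyaura coupling of triflate 9) and the acid is masked as its ethyl ester. This leads back to phenol 8. The phenol serves twice: as the coupling handle and as the control element of the next disconnection.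

**8 to 5 and 6.** The C–S and C–N bonds of ring E are cut to give hypotaurine 6 and hydroxyquinone 5. Done at this stage, the free phenol of 5 is para to the ring-fusion carbon that carries C8=O and deactivates that carbonyl, so the sulfinate is steered to C7. With the isopropenyl or triflate group in place instead, the two carbonyls are nearly equivalent. The forward reaction must add sulfur before nitrogen.

**5 to 1 and 2.** Two C–C bonds of ring C are cut (Diels–Alder benzannulation). Silylation of commercial 1 gives diene 3, which adds to 1,4-benzoquinone 2. Loss of ethanol aromatises the ring, and the ortho hydroxy/ester pattern arrives complete. Because 2 is symmetric there is no regiochemistry to control.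

## Roads not taken

**Alternative 1:** (the obvious route) Cut the C1–aryl bond and set C1 by catalytic asymmetric conjugate addition of a dimethoxynaphthylboronic acid to the commercial β-methyl cyclohexenone, giving ketone A1.
- The ketone of A1 is on the wrong carbon. It must become C3 (CH3, alkene), and the CH2 between it and the quaternary centre must be formylated at the most hindered α-position.
- The arene must then be carboxylated at a naphthalene β-position.
- The quinone and thiazine come last, so hypotaurine meets an unbiased quinone (both regioisomers) and an amine-sensitive enol lactone.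
- The count is well above ten linear steps, and every ring-forming event is separate.

**Alternative 2:** Cut the lactone C–O bond as a retro-Baeyer–Villiger step, back to the carbocyclic aryl vinyl ketone A2.
- The forward step is peracid oxidation with alkenyl migration. It has to beat epoxidation of the electron-rich cross-conjugated diene and the competing aryl migration.
- A2 still contains the quaternary centre in a fused ring system, so the whole polycyclisation problem of this natural-product family remains unsolved before the key step.

**Alternative 3:** Cut C1–aryl and the lactone C–O together: conjugate addition of an ortho-ester aryl metal to the cross-conjugated dienal A3, the dienolate closing ring B by O-acylation.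
- The idea is short, but the acceptor is a tetrasubstituted enal for which enantioselective aryl addition has no close precedent, and A3 is an oxidation-prone dihydrobenzaldehyde.
- An aryl metal is incompatible with the aminoquinone, which forces thiazine formation to the end, with the regiochemical and aminolysis problems of alternative 1.

The chosen plan sets C1 by a pericyclic transfer from a centre bought from the chiral pool, and carries a finished ring D/E through it.

Key step: step 10

Assumption: CIP analysis of the given SMILES gives (S) at the quaternary carbon (C2 > aryl > C6 > CH3); compounds 1, 2, 6, 10 and 13 are taken as commercial.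

## Route

Step 1
Reactants: 1 ethyl 2-(ethoxymethylidene)-3-oxobutanoate (E/Z mixture); 2 1,4-benzoquinone (2.5 equiv)
Product: 5 ethyl 3-hydroxy-5,8-dioxo-5,8-dihydronaphthalene-2-carboxylate, via silyloxydiene 3 (not isolated), via naphthalenetriol ester 4 (not isolated)
Conditions: Me3SiOTf, Et3N, CH2Cl2, 0 °C; then 2, rt; then CF3CO2H (cat.), rt
Reagents that add atoms: none
Why: The acetyl CH3 is the only enolisable site of 1, so silylation should give the 1-ethoxy-3-silyloxy diene 3, which adds to 2 in a Diels–Alder reaction; acid then eliminates ethanol and the silyl group to aromatise the new ring (4), and the excess quinone oxidises 4 to 5. The quinone 5 forms only after the diene is consumed, which guards against a second cycloaddition.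

Step 2
Reactants: 5 ethyl 3-hydroxy-5,8-dioxo-5,8-dihydronaphthalene-2-carboxylate; 6 hypotaurine (2-aminoethanesulfinic acid)
Product: 8 ethyl 7-hydroxy-5,10-dioxo-3,4,5,10-tetrahydro-2H-naphtho[2,3-b][1,4]thiazine-8-carboxylate 1,1-dioxide, via sulfonylhydroquinone 7 (not isolated)
Conditions: NaOAc/AcOH buffer (pH 5), EtOH/H2O, rt; then NaHCO3 to pH 8, O2 (1 atm), rt
Reagents that add atoms: none
Why: This is the known annulation of hypotaurine onto 1,4-naphthoquinones (sulfinate Michael addition, reoxidation, intramolecular amine addition, reoxidation). At pH 5 only the sulfinate is nucleophilic, and the phenol makes C8=O a vinylogous acid, so C5=O (para-related to the ester) is the acceptor and sulfur should enter at C7. The nitrogen can then only close on C6, which gives the N/S orientation of 20.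

Step 3
Reactants: 8 ethyl 7-hydroxy-5,10-dioxo-3,4,5,10-tetrahydro-2H-naphtho[2,3-b][1,4]thiazine-8-carboxylate 1,1-dioxide
Product: 9 ethyl 5,10-dioxo-7-{[(trifluoromethyl)sulfonyl]oxy}-3,4,5,10-tetrahydro-2H-naphtho[2,3-b][1,4]thiazine-8-carboxylate 1,1-dioxide
Conditions: PhNTf2, Et3N, DMAP (cat.), CH2Cl2/DMF, 0 °C → rt
Reagents that add atoms: N-phenylbis(trifluoromethanesulfonimide), O=S(=O)(N(c1ccccc1)S(=O)(=O)C(F)(F)F)C(F)(F)F
Why: O-sulfonylation of the acidic salicylate-type phenol with a mild triflimide; the vinylogous amide N–H is far less nucleophilic and should not react.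

Step 4
Reactants: 9 ethyl 5,10-dioxo-7-{[(trifluoromethyl)sulfonyl]oxy}-3,4,5,10-tetrahydro-2H-naphtho[2,3-b][1,4]thiazine-8-carboxylate 1,1-dioxide; 10 4,4,5,5-tetramethyl-2-(prop-1-en-2-yl)-1,3,2-dioxaborolane
Product: 11 ethyl 5,10-dioxo-7-(prop-1-en-2-yl)-3,4,5,10-tetrahydro-2H-naphtho[2,3-b][1,4]thiazine-8-carboxylate 1,1-dioxide
Conditions: Pd(OAc)2 (5 mol %), SPhos (10 mol %), K3PO4, toluene/H2O (10:1), 80 °C
Reagents that add atoms: none
Why: Suzuki–Miyaura coupling of an aryl triflate ortho to an ester; the fully substituted aminoquinone has no free quinone position for base or phosphine to attack.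

Step 5
Reactants: 11 ethyl 5,10-dioxo-7-(prop-1-en-2-yl)-3,4,5,10-tetrahydro-2H-naphtho[2,3-b][1,4]thiazine-8-carboxylate 1,1-dioxide
Product: 12 5,10-dioxo-7-(prop-1-en-2-yl)-3,4,5,10-tetrahydro-2H-naphtho[2,3-b][1,4]thiazine-8-carboxylic acid 1,1-dioxide
Conditions: LiOH·H2O, THF/H2O, rt → 40 °C; then 1 M HCl to pH 3, 0 °C
Reagents that add atoms: lithium hydroxide, [Li+].[OH-]
Why: Ester saponification; the N–H is deprotonated and protects the quinone, and brief cold acidification avoids acid-catalysed addition of the acid to the isopropenyl group.

Step 6
Reactants: 13 (S)-2-methylglycidol, (2S)-(2-methyloxiran-2-yl)methanol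
Product: 14 (R)-2-methyloxirane-2-carbaldehyde
Conditions: PhI(OAc)2, TEMPO (10 mol %), CH2Cl2, rt; used as a solution
Reagents that add atoms: none
Why: Aminoxyl-catalysed oxidation of a primary alcohol; the stereocentre is quaternary and cannot epimerise (the descriptor changes only because CHO outranks the ring CH2).

Step 7
Reactants: 14 (R)-2-methyloxirane-2-carbaldehyde
Product: 15 (S)-2-ethynyl-2-methyloxirane
Conditions: MeC(O)C(N2)P(O)(OMe)2, K2CO3, MeOH, 0 °C → rt
Reagents that add atoms: dimethyl (1-diazo-2-oxopropyl)phosphonate, CC(=O)C(=[N+]=[N-])P(=O)(OC)OC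
Why: Seyferth–Gilbert homologation in the Ohira–Bestmann form; with no α-hydrogen there is no racemisation, and a 2,2-disubstituted epoxide should survive K2CO3/MeOH at room temperature.

Step 8
Reactants: 15 (S)-2-ethynyl-2-methyloxirane
Product: 16 (R)-3-methylpent-1-en-4-yn-3-ol
Conditions: Me3S+ I−, n-BuLi (3.3 equiv each), THF, −20 °C → rt
Reagents that add atoms: trimethylsulfonium iodide, C[S+](C)C.[I-]
Why: Dimethylsulfonium methylide opens the epoxide at its CH2, and the sulfonium alkoxide eliminates dimethyl sulfide to give the one-carbon-homologated allylic alcohol, a known conversion of terminal and 2,2-disubstituted epoxides. The C–O bond at the stereocentre is retained; excess ylide covers the acidic alkyne C–H.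

Step 9
Reactants: 12 5,10-dioxo-7-(prop-1-en-2-yl)-3,4,5,10-tetrahydro-2H-naphtho[2,3-b][1,4]thiazine-8-carboxylic acid 1,1-dioxide; 16 (R)-3-methylpent-1-en-4-yn-3-ol
Product: 18 (3R)-3-methylpent-1-en-4-yn-3-yl 5,10-dioxo-7-(prop-1-en-2-yl)-3,4,5,10-tetrahydro-2H-naphtho[2,3-b][1,4]thiazine-8-carboxylate 1,1-dioxide, via acid chloride 17 (not isolated)
Conditions: Me2C=C(Cl)NMe2, CH2Cl2, 0 °C → rt; then 16, Et3N, DMAP, CH2Cl2, rt → 40 °C
Reagents that add atoms: none
Why: The chloroenamine makes the acid chloride without releasing HCl (which would attack the isopropenyl group), and DMAP-catalysed acylation of tertiary propargylic alcohols by aroyl chlorides is standard. Acylation at oxygen leaves the carbinol centre untouched.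

Step 10
Reactants: 18 (3R)-3-methylpent-1-en-4-yn-3-yl 5,10-dioxo-7-(prop-1-en-2-yl)-3,4,5,10-tetrahydro-2H-naphtho[2,3-b][1,4]thiazine-8-carboxylate 1,1-dioxide
Product: 20 target CNP0348176.1, (S) at the quaternary carbon, via allenyl ester 19 (not isolated)
Conditions: AgSbF6 (5 mol %), PhCl, 40 °C; filter through basic Al2O3; then PhCl (0.005 M), BHT, 120 °C
Reagents that add atoms: none
Why: Proposed new method: (1) The cationic silver salt binds the terminal alkyne, the ester carbonyl oxygen attacks the distal alkyne carbon C7 and the six-membered dioxinylium intermediate opens at C3–O, a suprafacial [3,3] acyloxy shift that should turn the (R) carbinol centre of 18 into the (Ra) axis of allenyl ester 19. (2) On heating at high dilution the vinylallene unit of 19 (C2=C3–C4=C5, s-cis) should add across the isopropenyl group (C1=C6) in a concerted, thermally allowed suprafacial [4+2] cycloaddition that forms C1–C2 and C5–C6 and leaves C2=C7 as the exocyclic enol ester. (3) The closest known reaction types are the silver-catalysed propargyl ester to allenyl ester rearrangement of tertiary ethynylcarbinyl carboxylates, tandem acyloxy shift/cycloadditions of propargylic esters that carry the 2π partner in the acyl group, and the intramolecular Diels–Alder reaction of carbon-tethered vinylallenes with centre-to-axis-to-centre chirality transfer; the new element is a [4+2] in which the migrating carboxylate is itself the tether. (4) Ring A closes by the [4+2] itself (six-membered, two new C–C bonds), and ring B is the seven-membered ring completed by the C1–C2 bond (C1, C2, C7, O, C=O and the two arene carbons), which requires the ester to react through its s-cis rotamer. (5) C1 is controlled by the allene axis: the acyloxy oxygen on C7 lies over one face of the diene only, the alkene can reach only that face, and the short, nearly planar benzoate tether should hold the aryl group back over C7 with the CH3 group on the side of the C3 methyl, which maps (R)-18 onto (S)-20. (6) The step needs 1,3- over 1,2-acyloxy migration (silver, not gold or platinum salts, which send terminal alkynes down the 1,2 path), no ionisation or allylic transposition of the tertiary ester (non-nucleophilic counter-ion, no protic acid), and survival of the allene configuration (low silver loading, silver removed before heating). (7) Intermolecular reactions are suppressed by dilution and a radical inhibitor, and the tetrasubstituted amino-sulfonyl quinone alkene is too electron-rich and hindered to compete as a dienophile. (8) Strain release from allene to alkene and the electron-poor aryl group on the dienophile should compensate for the unactivated 1,1-disubstituted alkene.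

## Compound list

1 | ethyl 2-(ethoxymethylidene)-3-oxobutanoate | CCOC=C(C(C)=O)C(=O)OCC | starting material
2 | 1,4-benzoquinone | O=C1C=CC(=O)C=C1 | starting material
3 | ethyl 2-(ethoxymethylidene)-3-[(trimethylsilyl)oxy]but-3-enoate | CCOC=C(C(=C)O[Si](C)(C)C)C(=O)OCC | intermediate
4 | ethyl 3,5,8-trihydroxynaphthalene-2-carboxylate | CCOC(=O)c1cc2c(O)ccc(O)c2cc1O | intermediate
5 | ethyl 3-hydroxy-5,8-dioxo-5,8-dihydronaphthalene-2-carboxylate | CCOC(=O)c1cc2C(=O)C=CC(=O)c2cc1O | intermediate
6 | hypotaurine (2-aminoethanesulfinic acid) | NCCS(=O)O | starting material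
7 | ethyl 7-[(2-aminoethyl)sulfonyl]-3,5,8-trihydroxynaphthalene-2-carboxylate | CCOC(=O)c1cc2c(O)c(S(=O)(=O)CCN)cc(O)c2cc1O | intermediate
8 | ethyl 7-hydroxy-5,10-dioxo-3,4,5,10-tetrahydro-2H-naphtho[2,3-b][1,4]thiazine-8-carboxylate 1,1-dioxide | CCOC(=O)c1cc2C(=O)C3=C(NCCS3(=O)=O)C(=O)c2cc1O | intermediate
9 | ethyl 5,10-dioxo-7-{[(trifluoromethyl)sulfonyl]oxy}-3,4,5,10-tetrahydro-2H-naphtho[2,3-b][1,4]thiazine-8-carboxylate 1,1-dioxide | CCOC(=O)c1cc2C(=O)C3=C(NCCS3(=O)=O)C(=O)c2cc1OS(=O)(=O)C(F)(F)F | intermediate
10 | 4,4,5,5-tetramethyl-2-(prop-1-en-2-yl)-1,3,2-dioxaborolane | CC(=C)B1OC(C)(C)C(C)(C)O1 | starting material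
11 | ethyl 5,10-dioxo-7-(prop-1-en-2-yl)-3,4,5,10-tetrahydro-2H-naphtho[2,3-b][1,4]thiazine-8-carboxylate 1,1-dioxide | CCOC(=O)c1cc2C(=O)C3=C(NCCS3(=O)=O)C(=O)c2cc1C(C)=C | intermediate
12 | 5,10-dioxo-7-(prop-1-en-2-yl)-3,4,5,10-tetrahydro-2H-naphtho[2,3-b][1,4]thiazine-8-carboxylic acid 1,1-dioxide | OC(=O)c1cc2C(=O)C3=C(NCCS3(=O)=O)C(=O)c2cc1C(C)=C | intermediate
13 | (S)-2-methylglycidol, (2S)-(2-methyloxiran-2-yl)methanol | C[C@]1(CO)CO1 | starting material
14 | (R)-2-methyloxirane-2-carbaldehyde | C[C@]1(C=O)CO1 | intermediate
15 | (S)-2-ethynyl-2-methyloxirane | C[C@]1(C#C)CO1 | intermediate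
16 | (R)-3-methylpent-1-en-4-yn-3-ol | C[C@](O)(C#C)C=C | intermediate
17 | 5,10-dioxo-7-(prop-1-en-2-yl)-3,4,5,10-tetrahydro-2H-naphtho[2,3-b][1,4]thiazine-8-carbonyl chloride 1,1-dioxide | ClC(=O)c1cc2C(=O)C3=C(NCCS3(=O)=O)C(=O)c2cc1C(C)=C | intermediate
18 | (3R)-3-methylpent-1-en-4-yn-3-yl 5,10-dioxo-7-(prop-1-en-2-yl)-3,4,5,10-tetrahydro-2H-naphtho[2,3-b][1,4]thiazine-8-carboxylate 1,1-dioxide | C[C@](OC(=O)c1cc2C(=O)C3=C(NCCS3(=O)=O)C(=O)c2cc1C(C)=C)(C#C)C=C | intermediate
19 | (Ra)-3-methylpenta-1,2,4-trien-1-yl 5,10-dioxo-7-(prop-1-en-2-yl)-3,4,5,10-tetrahydro-2H-naphtho[2,3-b][1,4]thiazine-8-carboxylate 1,1-dioxide | C=CC(C)=[C@]=C([H])OC(=O)c1cc2C(=O)C3=C(NCCS3(=O)=O)C(=O)c2cc1C(C)=C | intermediate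
20 | CNP0348176.1, (S)-configured pentacyclic dienol lactone | CC1=CCC[C@]2(C)C1=COC(=O)c1cc3c(cc12)C(=O)C1=C(C3=O)S(=O)(=O)CCN1 | target

## Step count and least certain steps

Total: 10 steps. Longest linear sequence: 7 steps (steps 1–5, 9, 10); steps 6–8 form a three-step branch.

**Step 10 (key step, proposed new method).** Several processes could go wrong:
- 1,2- instead of 1,3-migration of the carboxylate, or ionisation of the doubly activated tertiary ester with allylic transposition;
- racemisation of the allene axis by the silver salt before cycloaddition;
- oligomerisation of the vinylallene because the strained seven-membered tether reaches the transition state too slowly;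
- delivery of the alkene in the other rotameric orientation, which would erode or invert the configuration at C1.

If the transfer is clean but of the opposite sense, the route is run from (R)-2-methylglycidol instead. Racemic 16 is a commodity chemical, so the step can be piloted before any chiral material is used.

Fallback from known chemistry, setting out from triflate 9 and returning at 20. Palladium-catalysed borylation of 9 with tetrahydroxydiboron would give arylboronic acid F1. The alkene partner would be made by copper-catalysed coupling of the Grignard reagent of 2-(2-bromoethyl)-2-methyl-1,3-dioxolane with (E)-4-chloro-3-methylbut-2-enyl acetate to ketal acetate F2, and removal of both protecting groups (K2CO3/MeOH, then aqueous acid) to (E)-8-hydroxy-6-methyloct-6-en-2-one F3. An enantioselective redox-relay oxidative Heck arylation of F3 with F1 (divalent palladium, pyridine–oxazoline ligand, O2; ligand enantiomer to be assigned on a model) adds the aryl group to the methyl-bearing alkene carbon and walks the metal to the carbinol, giving the β-quaternary keto aldehyde F4. Amine-mediated intramolecular aldol condensation (piperidine, AcOH) would close ring A as enal ester F5. Saponification gives enal acid F6, and enol lactonisation (Ac2O, NaOAc), in which the extended dienol of the enal is O-acylated, would return 20.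

**Step 2.** What may go wrong: conjugate addition of the sulfinate, or of free amine, at C6 instead of C7 (loss of regiocontrol), and slow reoxidation of the sulfonyl hydroquinone. Fallback from 5 back to 8: thia-Michael addition of cysteamine (a softer nucleophile that adds more selectively β to the more electrophilic carbonyl), air oxidation and ring closure would give thiazine sulfide F7. Oxidation at sulfur (H2O2, Na2WO4 cat.) would then give 8. No alkene or enol ester is present at this stage.

**Step 1.** What may go wrong: slow cycloaddition of the ester-deactivated diene (only the isomer with the ethoxy group pointing outward can react through s-cis), or a second cycloaddition on 5. Fallback from 2 back to 8, with the ester introduced by carbonylation instead: Diels–Alder reaction of 2 with commercial 2-(trimethylsilyloxy)buta-1,3-diene, desilylation and oxidation would give 6-hydroxynaphthalene-1,4-dione F8. The hypotaurine annulation of step 2, under the same phenol control, would give hydroxy thiazine dioxide F9. Iodination ortho to the phenol at the position remote from the ring fusion (N-iodosuccinimide) would give iodophenol F10, and palladium-catalysed ethoxycarbonylation (CO, EtOH, Et3N) returns to 8.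

**Step 8.** What may go wrong: loss of the volatile epoxide and alcohol on isolation, and side reactions of the lithium acetylide. Fallback from 13 back to 16, with the order reversed so that the intermediates are not volatile: opening of 13 itself with excess dimethylsulfonium methylide (the Payne rearrangement of 13 is degenerate and returns the same enantiomer) would give (R)-2-methylbut-3-ene-1,2-diol F11. Oxidation of the primary alcohol (TEMPO, PhI(OAc)2) would give (R)-2-hydroxy-2-methylbut-3-enal F12, which is homologated to 16 with dimethyl (1-diazo-2-oxopropyl)phosphonate and K2CO3 in MeOH.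

## Further compounds

F1 | step 10 | [8-(ethoxycarbonyl)-1,1,5,10-tetraoxo-3,4,5,10-tetrahydro-2H-naphtho[2,3-b][1,4]thiazin-7-yl]boronic acid | CCOC(=O)c1cc2C(=O)C3=C(NCCS3(=O)=O)C(=O)c2cc1B(O)O
F2 | step 10 | (2E)-3-methyl-6-(2-methyl-1,3-dioxolan-2-yl)hex-2-en-1-yl acetate | CC(=O)OC/C=C(\C)CCCC1(C)OCCO1
F3 | step 10 | (6E)-8-hydroxy-6-methyloct-6-en-2-one | CC(=O)CCC/C(C)=C/CO
F4 | step 10 | ethyl 7-[(3R)-3-methyl-1,7-dioxooctan-3-yl]-5,10-dioxo-3,4,5,10-tetrahydro-2H-naphtho[2,3-b][1,4]thiazine-8-carboxylate 1,1-dioxide | CC(=O)CCC[C@](C)(CC=O)c1cc2C(=O)C3=C(S(=O)(=O)CCN3)C(=O)c2cc1C(=O)OCC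
F5 | step 10 | ethyl 7-[(1S)-2-formyl-1,3-dimethylcyclohex-2-en-1-yl]-5,10-dioxo-3,4,5,10-tetrahydro-2H-naphtho[2,3-b][1,4]thiazine-8-carboxylate 1,1-dioxide | CC1=C(C=O)[C@@](C)(CCC1)c1cc2C(=O)C3=C(S(=O)(=O)CCN3)C(=O)c2cc1C(=O)OCC
F6 | step 10 | 7-[(1S)-2-formyl-1,3-dimethylcyclohex-2-en-1-yl]-5,10-dioxo-3,4,5,10-tetrahydro-2H-naphtho[2,3-b][1,4]thiazine-8-carboxylic acid 1,1-dioxide | CC1=C(C=O)[C@@](C)(CCC1)c1cc2C(=O)C3=C(S(=O)(=O)CCN3)C(=O)c2cc1C(=O)O
F7 | step 2 | ethyl 7-hydroxy-5,10-dioxo-3,4,5,10-tetrahydro-2H-naphtho[2,3-b][1,4]thiazine-8-carboxylate | CCOC(=O)c1cc2C(=O)C3=C(NCCS3)C(=O)c2cc1O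
F8 | step 1 | 6-hydroxynaphthalene-1,4-dione | O=C1C=CC(=O)c2cc(O)ccc12
F9 | step 1 | 7-hydroxy-3,4-dihydro-2H-naphtho[2,3-b][1,4]thiazine-5,10-dione 1,1-dioxide | Oc1ccc2C(=O)C3=C(NCCS3(=O)=O)C(=O)c2c1
F10 | step 1 | 7-hydroxy-8-iodo-3,4-dihydro-2H-naphtho[2,3-b][1,4]thiazine-5,10-dione 1,1-dioxide | Oc1c(I)cc2C(=O)C3=C(NCCS3(=O)=O)C(=O)c2c1
F11 | step 8 | (R)-2-methylbut-3-ene-1,2-diol | C[C@](O)(CO)C=C
F12 | step 8 | (R)-2-hydroxy-2-methylbut-3-enal | C[C@](O)(C=O)C=C
A1 | alternative 1 | (R)-3-(5,8-dimethoxynaphthalen-2-yl)-3-methylcyclohexan-1-one | C[C@]1(CCCC(=O)C1)c1ccc2c(OC)ccc(OC)c2c1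
A2 | alternative 2 | carbocyclic aryl vinyl ketone corresponding to 20 without the lactone ring oxygen, same arrangement at the quaternary carbon | CC1=CCC[C@]2(C)C1=CC(=O)c1cc3c(cc12)C(=O)C1=C(C3=O)S(=O)(=O)CCN1
A3 | alternative 3 | 2,6-dimethylcyclohexa-1,5-diene-1-carbaldehyde | CC1=CCCC(C)=C1C=O
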